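**Plan**
- Retrosynthesis: after end-game changes at C2' (MOM ether) and C6' (acetate in place of a silyl ether), ring A, the benzoate ring, is cut at C1–C2 and C3–C4. One stage earlier the diaryl ether is cut at the bond from oxygen to C6.
- Enabling feature: ring A is a salicylate (C1 CO2Me, C2 OH, C4 CH3, C6 OAr). Its C1, C6, C5 and C4 are therefore C3, C4, C5 and C6 of a 3-methoxycarbonyl-6-methyl-2-pyrone bearing the ring B aryloxy group at C4, and C2 (with its oxygen) plus C3 are a ketene acetal.
- Forward: ring B (C1' O, C2' OMOM, C4' OCH3, C6' CH2OTIPS) is dressed in five steps from 2-hydroxy-5-methoxybenzaldehyde. The pyrone ring is closed from dimethyl malonate and an acetylketene source, and the two are joined by addition–elimination at pyrone C4.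
- Ring A arises last, by inverse-electron-demand [4+2] cycloaddition, loss of CO2 and loss of trimethylsilanol. Desilylation, acetylation and MOM cleavage finish the synthesis.
- Stereochemistry: the target is achiral. The only stereocentres are the bridgeheads of the cycloadduct, and they are transient.

Key step: step 10

Assumption: conjugate bases formed in the flask (phenoxides, enolates) are treated as the salt form of the numbered parent compound and get no number of their own.

Step 1
Reactants: 1 2-hydroxy-5-methoxybenzaldehyde
Product: 2 3-bromo-2-hydroxy-5-methoxybenzaldehyde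
Conditions: Br2 (1.05 equiv), NaOAc, AcOH, rt
Reagents that add atoms: bromine, BrBr
Why: Electrophilic aromatic bromination in which the free phenol is the strongest director and its para position is blocked by the methoxy group, so bromine should enter at C3, ortho to the hydroxyl.

Step 2
Reactants: 2 3-bromo-2-hydroxy-5-methoxybenzaldehyde
Product: 3 2,3-dihydroxy-5-methoxybenzaldehyde
Conditions: NaOH (aq), Cu powder, reflux, N2; then HCl
Reagents that add atoms: sodium hydroxide, [Na+].[OH-]
Why: Copper-mediated Ullmann-type hydroxylation of an ortho-bromophenoxide, the reaction that turns 5-bromovanillin into 5-hydroxyvanillin, should exchange bromide for hydroxide while the phenoxide charge shields the non-enolisable aldehyde from Cannizzaro disproportionation and the nitrogen blanket keeps the catechol from autoxidation.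

Step 3
Reactants: 3 2,3-dihydroxy-5-methoxybenzaldehyde
Product: 4 2-hydroxy-5-methoxy-3-(methoxymethoxy)benzaldehyde
Conditions: NaH (2.2 equiv), THF–DMF, 0 °C; MOMCl (1.0 equiv), 0 °C; aq NH4Cl
Reagents that add atoms: chloromethyl methyl ether, COCCl
Why: Regioselective Williamson mono-alkylation of a catechol dianion, in which the C2 phenoxide is delocalised into the ortho formyl group, so the unconjugated and more nucleophilic C3 phenoxide should take up the single equivalent of alkylating agent.

Step 4
Reactants: 4 2-hydroxy-5-methoxy-3-(methoxymethoxy)benzaldehyde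
Product: 5 2-(hydroxymethyl)-4-methoxy-6-(methoxymethoxy)phenol
Conditions: NaBH4, MeOH–THF, 0 °C
Reagents that add atoms: none
Why: Borohydride reduction of an aryl aldehyde, to which the MOM acetal and the aryl ethers are inert.

Step 5
Reactants: 5 2-(hydroxymethyl)-4-methoxy-6-(methoxymethoxy)phenol
Product: 6 4-methoxy-2-(methoxymethoxy)-6-[(triisopropylsilyloxy)methyl]phenol
Conditions: TIPSCl (1.05 equiv), imidazole, CH2Cl2, 0 °C to rt
Reagents that add atoms: chlorotriisopropylsilane, CC(C)[Si](Cl)(C(C)C)C(C)C
Why: Chemoselective silylation in which the bulky silyl chloride should react at the unhindered primary benzylic alcohol much faster than at the phenol flanked by two ortho substituents, as in the known monosilylation of salicyl alcohols.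

Step 6
Reactants: 7 dimethyl malonate; 8 2,2,6-trimethyl-4H-1,3-dioxin-4-one
Product: 11 methyl 4-hydroxy-6-methyl-2-oxo-2H-pyran-3-carboxylate, via acetylketene 9 (not isolated), via dimethyl 2-(3-oxobutanoyl)malonate 10 (not isolated)
Conditions: NaH (1.05 equiv), THF, 0 °C; slow addition of 8 in toluene at 110 °C with distillation of THF and acetone; then 1 M HCl
Reagents that add atoms: none
Why: Thermal retro-[4+2] cleavage of the dioxinone releases acetylketene, which C-acylates the sodium malonate, and the enolised tricarbonyl product lactonises onto one ester with loss of methanol, the acylation–cyclisation sequence known for malonates and diketene.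

Step 7
Reactants: 11 methyl 4-hydroxy-6-methyl-2-oxo-2H-pyran-3-carboxylate
Product: 12 methyl 6-methyl-2-oxo-4-(tosyloxy)-2H-pyran-3-carboxylate
Conditions: TsCl, Et3N, CH2Cl2, 0 °C to rt
Reagents that add atoms: 4-toluenesulfonyl chloride, Cc1ccc(cc1)S(=O)(=O)Cl
Why: O-Sulfonylation of the acidic vinylogous-acid hydroxyl, standard for 4-hydroxy-2-pyrones, turns C4 into a vinylogous acyl sulfonate.

Step 8
Reactants: 12 methyl 6-methyl-2-oxo-4-(tosyloxy)-2H-pyran-3-carboxylate; 6 4-methoxy-2-(methoxymethoxy)-6-[(triisopropylsilyloxy)methyl]phenol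
Product: 13 methyl 4-{4-methoxy-2-(methoxymethoxy)-6-[(triisopropylsilyloxy)methyl]phenoxy}-6-methyl-2-oxo-2H-pyran-3-carboxylate
Conditions: 6, NaH (1.0 equiv), THF, 0 °C; then 12, 0 °C to rt
Reagents that add atoms: none
Why: Addition–elimination (vinylogous acyl substitution), known for 4-halo- and 4-sulfonyloxy-2-pyrones with phenoxides, should succeed because C4 is beta to both the lactone carbonyl and the ester, so even the 2,6-disubstituted phenoxide adds and expels tosylate, and the stoichiometric preformed phenoxide leaves no free base to open the pyrone.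

Step 9
Reactants: 14 trimethylsilyl acetate
Product: 15 1,1-bis(trimethylsilyloxy)ethene
Conditions: LDA, THF, −78 °C; TMSCl, −78 °C to rt; filtration and distillation
Reagents that add atoms: chlorotrimethylsilane, C[Si](C)(C)Cl
Why: Kinetic enolisation of the silyl ester and O-silylation is the established preparation of ketene bis(silyl) acetals, and any C-silylated isomer formed alongside is inert in the next step.

Step 10
Reactants: 13 methyl 4-{4-methoxy-2-(methoxymethoxy)-6-[(triisopropylsilyloxy)methyl]phenoxy}-6-methyl-2-oxo-2H-pyran-3-carboxylate; 15 1,1-bis(trimethylsilyloxy)ethene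
Product: 19 methyl 2-hydroxy-6-{4-methoxy-2-(methoxymethoxy)-6-[(triisopropylsilyloxy)methyl]phenoxy}-4-methylbenzoate, via bridged lactone cycloadduct 16 (not isolated), via bis(trimethylsilyloxy)cyclohexadiene 17 (not isolated), via aryl trimethylsilyl ether 18 (not isolated)
Conditions: 15 (5 equiv), toluene, 110 °C, sealed tube; then 5% aq citric acid, THF, rt
Reagents that add atoms: none
Why: Proposed new method: the diene C3=C4–C5=C6 of 13, made electron-poor by the C3 ester and the lactone carbonyl, should take up the electron-rich alkene of 15 in an inverse-electron-demand [4+2] cycloaddition in which the nucleophilic CH2 bonds to pyrone C6 and the acetal carbon to C3, giving bridged lactone 16; retro-[4+2] extrusion of CO2 then gives diene 17, 1,2-elimination of trimethylsilanol aromatises it to 18, and the aqueous citric acid wash frees the C2 phenol without harming MOM or TIPS. The closest known reaction type is the thermal cycloaddition–decarboxylation of 3-alkoxycarbonyl-2-pyrones with 1,1-dialkoxyethenes, which gives salicylate ethers; neither a 4-aryloxy pyrone nor a bis(silyl) ketene acetal has been shown in it, hence the label. Ring A is closed by an intermolecular [4+2] annulation (four carbons from the pyrone, two from the ketene acetal) that forms C1–C2 and C3–C4, and aromatisation makes the closure irreversible. The two bridgehead stereocentres of 16 are fixed relative to each other by the bicycle, arise racemic and vanish when CO2 leaves, so nothing has to be controlled and the product is achiral. Regioselectivity (oxygen-bearing carbon next to the ester) follows from the matched polarisation of the partners, C6 being the vinylogous acceptor terminus of the pyrone and CH2 the donor terminus of the ketene acetal. Chemoselectivity for C6/C3 over addition–elimination at C4 is secured by the non-polar solvent and the absence of Lewis acid or fluoride, which disfavour a zwitterionic Michael pathway, and by the 2,6-disubstituted aryloxy ring, which stands roughly perpendicular to the pyrone and screens C4; the excess of 15 also scavenges the silanol released.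

Step 11
Reactants: 19 methyl 2-hydroxy-6-{4-methoxy-2-(methoxymethoxy)-6-[(triisopropylsilyloxy)methyl]phenoxy}-4-methylbenzoate
Product: 20 methyl 2-hydroxy-6-[2-(hydroxymethyl)-4-methoxy-6-(methoxymethoxy)phenoxy]-4-methylbenzoate
Conditions: TBAF, AcOH (1:1), THF, 0 °C to rt
Reagents that add atoms: none
Why: Fluoride-induced silyl ether cleavage driven by the Si–F bond, with acetic acid buffering so that neither the liberated alkoxide nor the ring A phenoxide attacks the methyl ester, and with the MOM ether inert.

Step 12
Reactants: 20 methyl 2-hydroxy-6-[2-(hydroxymethyl)-4-methoxy-6-(methoxymethoxy)phenoxy]-4-methylbenzoate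
Product: 21 methyl 2-[2-(acetoxymethyl)-4-methoxy-6-(methoxymethoxy)phenoxy]-6-hydroxy-4-methylbenzoate
Conditions: Ac2O (1.1 equiv), pyridine, CH2Cl2, 0 °C
Reagents that add atoms: acetic anhydride, CC(=O)OC(C)=O
Why: Chemoselective O-acetylation in which the primary benzylic alcohol is acylated by one equivalent of anhydride in pyridine without DMAP far faster than the ring A phenol, which is deactivated by its hydrogen bond to the ester carbonyl.

Step 13
Reactants: 21 methyl 2-[2-(acetoxymethyl)-4-methoxy-6-(methoxymethoxy)phenoxy]-6-hydroxy-4-methylbenzoate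
Product: 22 betaethrin A, methyl 2-[2-(acetoxymethyl)-6-hydroxy-4-methoxyphenoxy]-6-hydroxy-4-methylbenzoate
Conditions: TFA–CH2Cl2 (1:9), 0 °C; aq NaHCO3
Reagents that add atoms: none
Why: Acid-catalysed acetal cleavage of a phenolic MOM ether in an alcohol-free medium, so the acetate cannot transesterify, and the benzylic C–O bond, whose strongest ring donors (the C2' and C4' oxygens) stand meta to it, should not ionise at this temperature.

**Compound list**
1 | 2-hydroxy-5-methoxybenzaldehyde | COc1ccc(O)c(C=O)c1 | starting material
2 | 3-bromo-2-hydroxy-5-methoxybenzaldehyde | COc1cc(Br)c(O)c(C=O)c1 | intermediate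
3 | 2,3-dihydroxy-5-methoxybenzaldehyde | COc1cc(O)c(O)c(C=O)c1 | intermediate
4 | 2-hydroxy-5-methoxy-3-(methoxymethoxy)benzaldehyde | COCOc1cc(OC)cc(C=O)c1O | intermediate
5 | 2-(hydroxymethyl)-4-methoxy-6-(methoxymethoxy)phenol | COCOc1cc(OC)cc(CO)c1O | intermediate
6 | 4-methoxy-2-(methoxymethoxy)-6-[(triisopropylsilyloxy)methyl]phenol | COCOc1cc(OC)cc(CO[Si](C(C)C)(C(C)C)C(C)C)c1O | intermediate
7 | dimethyl malonate | COC(=O)CC(=O)OC | starting material
8 | 2,2,6-trimethyl-4H-1,3-dioxin-4-one | CC1=CC(=O)OC(C)(C)O1 | starting material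
9 | acetylketene (not isolated) | CC(=O)C=C=O | intermediate
10 | dimethyl 2-(3-oxobutanoyl)malonate (not isolated) | COC(=O)C(C(=O)OC)C(=O)CC(C)=O | intermediate
11 | methyl 4-hydroxy-6-methyl-2-oxo-2H-pyran-3-carboxylate | COC(=O)C1=C(O)C=C(C)OC1=O | intermediate
12 | methyl 6-methyl-2-oxo-4-(tosyloxy)-2H-pyran-3-carboxylate | COC(=O)C1=C(OS(=O)(=O)c2ccc(C)cc2)C=C(C)OC1=O | intermediate
13 | methyl 4-{4-methoxy-2-(methoxymethoxy)-6-[(triisopropylsilyloxy)methyl]phenoxy}-6-methyl-2-oxo-2H-pyran-3-carboxylate | COC(=O)C1=C(Oc2c(OCOC)cc(OC)cc2CO[Si](C(C)C)(C(C)C)C(C)C)C=C(C)OC1=O | intermediate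
14 | trimethylsilyl acetate | CC(=O)O[Si](C)(C)C | starting material
15 | 1,1-bis(trimethylsilyloxy)ethene | C=C(O[Si](C)(C)C)O[Si](C)(C)C | intermediate
16 | methyl 5-aryloxy-1-methyl-3-oxo-8,8-bis(trimethylsilyloxy)-2-oxabicyclo[2.2.2]oct-5-ene-4-carboxylate, aryl = ring B of 13 (racemic, one enantiomer drawn, not isolated) | COC(=O)[C@@]12C(=O)O[C@@](C)(C=C1Oc3c(OCOC)cc(OC)cc3CO[Si](C(C)C)(C(C)C)C(C)C)CC2(O[Si](C)(C)C)O[Si](C)(C)C | intermediate
17 | methyl 2-aryloxy-4-methyl-6,6-bis(trimethylsilyloxy)cyclohexa-1,3-diene-1-carboxylate, aryl = ring B of 13 (not isolated) | COC(=O)C1=C(Oc2c(OCOC)cc(OC)cc2CO[Si](C(C)C)(C(C)C)C(C)C)C=C(C)CC1(O[Si](C)(C)C)O[Si](C)(C)C | intermediate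
18 | methyl 2-{4-methoxy-2-(methoxymethoxy)-6-[(triisopropylsilyloxy)methyl]phenoxy}-4-methyl-6-(trimethylsilyloxy)benzoate (not isolated) | COC(=O)c1c(O[Si](C)(C)C)cc(C)cc1Oc1c(OCOC)cc(OC)cc1CO[Si](C(C)C)(C(C)C)C(C)C | intermediate
19 | methyl 2-hydroxy-6-{4-methoxy-2-(methoxymethoxy)-6-[(triisopropylsilyloxy)methyl]phenoxy}-4-methylbenzoate | COC(=O)c1c(O)cc(C)cc1Oc1c(OCOC)cc(OC)cc1CO[Si](C(C)C)(C(C)C)C(C)C | intermediate
20 | methyl 2-hydroxy-6-[2-(hydroxymethyl)-4-methoxy-6-(methoxymethoxy)phenoxy]-4-methylbenzoate | COC(=O)c1c(O)cc(C)cc1Oc1c(OCOC)cc(OC)cc1CO | intermediate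
21 | methyl 2-[2-(acetoxymethyl)-4-methoxy-6-(methoxymethoxy)phenoxy]-6-hydroxy-4-methylbenzoate | COC(=O)c1c(O)cc(C)cc1Oc1c(OCOC)cc(OC)cc1COC(C)=O | intermediate
22 | betaethrin A | COC(=O)c1c(O)cc(C)cc1Oc1c(O)cc(OC)cc1COC(C)=O | target

Total steps: 13. Longest linear sequence: 10 (steps 1–5, 8, 10–13).

**Steps most likely to fail**

Step 10 (Proposed new method).
- What may go wrong: the donor aryloxy group may raise the diene LUMO so far that cycloaddition becomes slower than thermal oxygen-to-carbon silyl migration in the ketene acetal. Alternatively, the ketene acetal may add at C4 and expel the aryloxide.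
- First remedy: high pressure (about 10 kbar, rt) followed by gentle heating would be tried, since it keeps the same disconnection.
- Fallback: ring A is bought instead of built, and the ether is made by a Buchwald–Hartwig-type C–O coupling, setting out from 6.
- Commercial methyl 2,6-dihydroxy-4-methylbenzoate (COC(=O)c1c(O)cc(C)cc1O) is monobenzylated (BnBr, K2CO3, acetone) to methyl 2-(benzyloxy)-6-hydroxy-4-methylbenzoate F1.
- Triflation (Tf2O, pyridine, CH2Cl2, 0 °C) gives methyl 2-(benzyloxy)-4-methyl-6-(trifluoromethylsulfonyloxy)benzoate F2.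
- Coupling with 6 (Pd(OAc)2, t-BuXPhos, K3PO4, toluene, 100 °C) gives methyl 2-(benzyloxy)-6-{4-methoxy-2-(methoxymethoxy)-6-[(triisopropylsilyloxy)methyl]phenoxy}-4-methylbenzoate F3.
- Hydrogenolysis of the aryl benzyl ether (H2, Pd/C, EtOAc) brings the sequence back to the route at 19.

Step 8.
- What may go wrong: the hindered phenoxide may attack sulfur instead of C4, which transfers the sulfonyl group. It may open the pyrone at C2 or C6, or it may simply add too slowly.
- Fallback: the sulfonate activation is abandoned, setting out from 11.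
- Treatment of 11 with (COCl)2 and catalytic DMF in CH2Cl2 gives the vinylogous acid chloride methyl 4-chloro-6-methyl-2-oxo-2H-pyran-3-carboxylate F4. Its small leaving group offers no second electrophilic centre.
- F4 is combined with neutral 6 and i-Pr2NEt in CH2Cl2, so that no hard free phenoxide is present, and the sequence returns to the route at 13.

Step 2.
- What may go wrong: the electron-rich catechol may degrade by oxidation in hot copper-containing alkali, the aldehyde may disproportionate, or conversion of the bromide may stay incomplete.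
- Fallback: the new oxygen is introduced through boron on a protected phenol. This also removes the need to differentiate the two catechol oxygens in step 3. The sequence sets out from 2.
- Benzylation (BnBr, K2CO3, DMF) gives 2-(benzyloxy)-3-bromo-5-methoxybenzaldehyde F5.
- Miyaura borylation (B2pin2, Pd(dppf)Cl2, KOAc, dioxane, 90 °C) gives 2-(benzyloxy)-5-methoxy-3-(4,4,5,5-tetramethyl-1,3,2-dioxaborolan-2-yl)benzaldehyde F6.
- Mild oxidation (NaBO3·4H2O, THF–H2O, rt, too mild for Dakin oxidation of the aldehyde) gives 2-(benzyloxy)-3-hydroxy-5-methoxybenzaldehyde F7.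
- MOMCl and i-Pr2NEt give 2-(benzyloxy)-5-methoxy-3-(methoxymethoxy)benzaldehyde F8.
- Brief hydrogenolysis (H2, Pd/C, EtOAc) returns to the route at 4. Partial over-reduction of the aldehyde would only give 5, the next compound.

**Further compounds**
F1 | step 10 | methyl 2-(benzyloxy)-6-hydroxy-4-methylbenzoate | COC(=O)c1c(O)cc(C)cc1OCc1ccccc1
F2 | step 10 | methyl 2-(benzyloxy)-4-methyl-6-(trifluoromethylsulfonyloxy)benzoate | COC(=O)c1c(OCc2ccccc2)cc(C)cc1OS(=O)(=O)C(F)(F)F
F3 | step 10 | methyl 2-(benzyloxy)-6-{4-methoxy-2-(methoxymethoxy)-6-[(triisopropylsilyloxy)methyl]phenoxy}-4-methylbenzoate | COC(=O)c1c(OCc2ccccc2)cc(C)cc1Oc1c(OCOC)cc(OC)cc1CO[Si](C(C)C)(C(C)C)C(C)C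
F4 | step 8 | methyl 4-chloro-6-methyl-2-oxo-2H-pyran-3-carboxylate | COC(=O)C1=C(Cl)C=C(C)OC1=O
F5 | step 2 | 2-(benzyloxy)-3-bromo-5-methoxybenzaldehyde | COc1cc(Br)c(OCc2ccccc2)c(C=O)c1
F6 | step 2 | 2-(benzyloxy)-5-methoxy-3-(4,4,5,5-tetramethyl-1,3,2-dioxaborolan-2-yl)benzaldehyde | COc1cc(B2OC(C)(C)C(C)(C)O2)c(OCc2ccccc2)c(C=O)c1
F7 | step 2 | 2-(benzyloxy)-3-hydroxy-5-methoxybenzaldehyde | COc1cc(O)c(OCc2ccccc2)c(C=O)c1
F8 | step 2 | 2-(benzyloxy)-5-methoxy-3-(methoxymethoxy)benzaldehyde | COCOc1cc(OC)cc(C=O)c1OCc1ccccc1
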